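**Retrosynthetic overview**
1. The polyene is cut at C11=C12 and C11'=C12' (carotenoid numbering, primed locants on the ε half): two Wittig olefinations on the C10 trienedial, C15 + C10 + C15.
2. The acetylenic C15 salt is cut at C8–C9 (Sonogashira coupling of a ring A ethynyl alcohol with the (E)-enol triflate of ethyl acetoacetate) and at C7≡C8 (one-carbon homologation of a ring A aldehyde).
3. Ring A is made in one flask from acetone (C4, C5 and the C5 methyl) and 3,3-dimethylpentanedial (C3, C2, C1, C6, C7): aldol addition closes C3–C4 and sets C3, cycloaldol condensation closes C5=C6.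
4. Enabling feature: in ring A the C3 carbinol is 1,3 to C5 and the C5=C6 alkene is conjugated to the exocyclic C7, so with C7 as a formyl group the ring is a β-hydroxy ketone retron and an enal retron at once; the quaternary C1 makes the four-carbon partner a symmetric dialdehyde with homotopic formyl groups that cannot cyclise on itself.
5. Ring order: ring A is the only ring formed (step 3); the ε ring with C6' is bought as (R)-α-ionone.

Key step: step 3

Assumption: (R)-α-ionone of high enantiomeric purity, (2E,4E,6E)-2,7-dimethylocta-2,4,6-trienedial and the prolinamide catalyst of step 3 are taken as purchasable.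

Step 1
Reactants: 1 3,3-dimethylglutaric anhydride
Product: 2 3,3-dimethylpentane-1,5-diol
Conditions: LiAlH4 (2.5 equiv), THF, 0 °C → reflux; H2O, aq. NaOH
Reagents that add atoms: none
Why: Exhaustive hydride reduction of a cyclic anhydride (LiAlH4 reduction) gives the symmetric diol; no stereocentre is involved.

Step 2
Reactants: 2 3,3-dimethylpentane-1,5-diol
Product: 3 3,3-dimethylpentanedial
Conditions: (COCl)2 (2.6 equiv), DMSO (5.2 equiv), CH2Cl2, −78 °C; Et3N (10 equiv), −78 → 0 °C; used as a cold solution
Reagents that add atoms: none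
Why: Swern oxidation activates both hydroxyls at −78 °C, so the dialdehyde should form without passing through the lactol that a slower oxidant would carry on to the lactone.

Step 3
Reactants: 3 3,3-dimethylpentanedial; 4 acetone (excess, also the solvent of the first stage)
Product: 7 (R)-4-hydroxy-2,6,6-trimethylcyclohex-1-ene-1-carbaldehyde, via open-chain aldol lactol 5 (not isolated), via cyclic aldol 6 (not isolated)
Conditions: (S)-N-[(S)-1-hydroxy-4-methyl-1,1-diphenylpentan-2-yl]pyrrolidine-2-carboxamide (10 mol %), acetone, −35 °C, slow addition of 3; then acetone evaporated at 0 °C in the same flask, toluene, piperidinium acetate (20 mol %), rt → 40 °C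
Reagents that add atoms: none
Why: Proposed new method: a one-flask amine-catalysed [2+4] annulation of acetone with a 1,5-dialdehyde, whose two halves are known reaction types (prolinamide-catalysed enamine aldol of acetone onto an aliphatic aldehyde, and amine-salt cycloaldol condensation of a 7-oxoaldehyde to a 2-methylcyclohex-1-enecarbaldehyde) but whose merger on one substrate is not. The acetone enamine of the catalyst adds to one of the two homotopic formyl groups (C3–C4) and the adduct 5 rests as its six-membered lactol; after the solvent switch the piperidine enamine of the remaining formyl group attacks the C5 ketone in a 6-(enolexo)-exo-trig closure (C5–C6) to give 6, which loses water by enamine-assisted E1cB to the conjugated tetrasubstituted enal, so the two transient centres of 6 vanish. The C3 carbinol is set by the catalyst alone in the first event: the amide N–H and the carbinol O–H bind the aldehyde so that the enamine attacks its Re face, the sense known for L-proline-derived catalysts, which corresponds to 3R. The step needs mono- over bis-addition of acetone, aldehyde-enamine over ketone-enol cyclisation and survival of the C3 hydroxyl: lactolisation of 5 (helped by the gem-dimethyl group) withdraws the second formyl group from acetone, secondary amines form enamines far faster from aldehydes than from methyl ketones, and the nearly neutral amine salt should not trigger β- or vinylogous elimination. The quaternary C1 also protects the dialdehyde itself, since its only intramolecular aldol would close a four-membered ring.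

Step 4
Reactants: 7 (R)-4-hydroxy-2,6,6-trimethylcyclohex-1-ene-1-carbaldehyde
Product: 8 (R)-4-ethynyl-3,5,5-trimethylcyclohex-3-en-1-ol
Conditions: dimethyl (1-diazo-2-oxopropyl)phosphonate (1.5 equiv), K2CO3 (2.5 equiv), MeOH, 0 °C → rt
Reagents that add atoms: dimethyl (1-diazo-2-oxopropyl)phosphonate, COP(=O)(OC)C(=[N+]=[N-])C(C)=O
Why: Seyferth–Gilbert homologation in its Ohira–Bestmann form turns the formyl group into the C7≡C8 alkyne; the fully substituted β-carbon of the enal disfavours conjugate addition of methanol and the carbonate base tolerates the free hydroxyl, whose stereocentre is untouched.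

Step 5
Reactants: 9 ethyl acetoacetate
Product: 10 ethyl (E)-3-(trifluoromethanesulfonyloxy)but-2-enoate
Conditions: Tf2O (1.2 equiv), aq. Me4NOH, hexane, 5 °C
Reagents that add atoms: trifluoromethanesulfonic anhydride, O=S(=O)(OS(=O)(=O)C(F)(F)F)C(F)(F)F
Why: O-sulfonylation of the β-keto ester enolate (enol triflate formation); with the non-chelating Me4N+ counter-ion the open enolate should be trapped as the (E)-triflate, whereas a chelating lithium counter-ion would give the (Z)-isomer.

Step 6
Reactants: 8 (R)-4-ethynyl-3,5,5-trimethylcyclohex-3-en-1-ol; 10 ethyl (E)-3-(trifluoromethanesulfonyloxy)but-2-enoate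
Product: 11 ethyl (2E)-5-[(4R)-4-hydroxy-2,6,6-trimethylcyclohex-1-en-1-yl]-3-methylpent-2-en-4-ynoate
Conditions: Pd(PPh3)4 (5 mol %), CuI (10 mol %), Et3N (3 equiv), THF, rt, degassed
Reagents that add atoms: none
Why: Sonogashira coupling forms C8–C9; oxidative addition of zerovalent palladium into the electron-poor enol triflate and reductive elimination both go with retention, so the (E)-geometry of 10 becomes the 9E geometry.

Step 7
Reactants: 11 ethyl (2E)-5-[(4R)-4-hydroxy-2,6,6-trimethylcyclohex-1-en-1-yl]-3-methylpent-2-en-4-ynoate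
Product: 12 (2E)-5-[(4R)-4-hydroxy-2,6,6-trimethylcyclohex-1-en-1-yl]-3-methylpent-2-en-4-yn-1-ol
Conditions: i-Bu2AlH (3.5 equiv), CH2Cl2, −78 → 0 °C; aq. potassium sodium tartrate
Reagents that add atoms: none
Why: 1,2-Reduction of the conjugated ester with i-Bu2AlH gives the allylic alcohol and leaves the enyne, the 9E geometry and C3 untouched.

Step 8
Reactants: 12 (2E)-5-[(4R)-4-hydroxy-2,6,6-trimethylcyclohex-1-en-1-yl]-3-methylpent-2-en-4-yn-1-ol
Product: 13 [(2E)-5-[(4R)-4-hydroxy-2,6,6-trimethylcyclohex-1-en-1-yl]-3-methylpent-2-en-4-yn-1-yl]triphenylphosphonium bromide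
Conditions: PPh3·HBr (1.05 equiv), CH2Cl2, 0 °C → rt, dark; crystallisation
Reagents that add atoms: triphenylphosphine hydrobromide, [Br-].[PH+](c1ccccc1)(c1ccccc1)c1ccccc1
Why: Phosphonium salt formation from an allylic alcohol: ionisation to the allylic cation and capture by PPh3 at the primary terminus, while the unactivated secondary C3 hydroxyl does not ionise.

Step 9
Reactants: 14 (R)-α-ionone
Product: 15 (1E)-3-methyl-1-[(1R)-2,6,6-trimethylcyclohex-2-en-1-yl]penta-1,4-dien-3-ol (both C3 epimers)
Conditions: CH2=CHMgBr (1.3 equiv), THF, −30 → 0 °C; H2O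
Reagents that add atoms: vinylmagnesium bromide, C=C[Mg]Br
Why: Grignard 1,2-addition to the methyl ketone; the low temperature should leave the doubly allylic C6' hydrogen alone, and the new carbinol centre is of no consequence because it is ionised in step 10.

Step 10
Reactants: 15 (1E)-3-methyl-1-[(1R)-2,6,6-trimethylcyclohex-2-en-1-yl]penta-1,4-dien-3-ol
Product: 16 [(2E,4E)-3-methyl-5-[(1R)-2,6,6-trimethylcyclohex-2-en-1-yl]penta-2,4-dien-1-yl]triphenylphosphonium bromide
Conditions: PPh3·HBr (1.05 equiv), MeOH, 0 °C → rt, dark; crystallisation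
Reagents that add atoms: triphenylphosphine hydrobromide, [Br-].[PH+](c1ccccc1)(c1ccccc1)c1ccccc1
Why: Ionisation of the tertiary bis-allylic carbinol to the pentadienyl cation and PPh3 capture at the primary terminus (phosphonium salt formation with allylic transposition); the 9'E isomer should dominate and be purified by crystallisation.

Step 11
Reactants: 16 [(2E,4E)-3-methyl-5-[(1R)-2,6,6-trimethylcyclohex-2-en-1-yl]penta-2,4-dien-1-yl]triphenylphosphonium bromide; 17 (2E,4E,6E)-2,7-dimethylocta-2,4,6-trienedial (3 equiv, excess recovered)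
Product: 20 (2E,4E,6E,8E,10E,12E)-2,7,11-trimethyl-13-[(1R)-2,6,6-trimethylcyclohex-2-en-1-yl]trideca-2,4,6,8,10,12-hexaenal, via ylide 18 (not isolated), via 11'E/11'Z olefin mixture 19 (not isolated)
Conditions: NaOMe (1.1 equiv, in MeOH) added slowly to 16 and 17, CH2Cl2, −10 °C → rt; then heptane, 90 °C, N2, dark
Reagents that add atoms: none
Why: Wittig olefination of a semi-stabilised allylic ylide with one formyl group of the symmetric dialdehyde used in excess forms C11'=C12', and the sterically strained 11'Z isomer should relax thermally to E.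

Step 12
Reactants: 13 [(2E)-5-[(4R)-4-hydroxy-2,6,6-trimethylcyclohex-1-en-1-yl]-3-methylpent-2-en-4-yn-1-yl]triphenylphosphonium bromide; 20 (2E,4E,6E,8E,10E,12E)-2,7,11-trimethyl-13-[(1R)-2,6,6-trimethylcyclohex-2-en-1-yl]trideca-2,4,6,8,10,12-hexaenal
Product: 23 (3R,6'R)-7,8-didehydro-β,ε-caroten-3-ol (crocoxanthin, CNP0322200.1), via ylide 21 (not isolated), via 11E/11Z olefin mixture 22 (not isolated)
Conditions: NaOMe (1.2 equiv, in MeOH), CH2Cl2, 0 °C → rt, N2, dark; then EtOAc, reflux; crystallisation
Reagents that add atoms: none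
Why: Wittig olefination forms C11=C12 in a convergent C15 + C25 union; the free hydroxyl is tolerated by NaOMe, the strained 11Z isomer should relax thermally, and both stereocentres (C3, C6') are remote from the reacting sites.

**Compound list**
1 | 3,3-dimethylglutaric anhydride | O=C1CC(C)(C)CC(=O)O1 | starting material
2 | 3,3-dimethylpentane-1,5-diol | OCCC(C)(C)CCO | intermediate
3 | 3,3-dimethylpentanedial | O=CCC(C)(C)CC=O | intermediate
4 | acetone | CC(C)=O | starting material
5 | (S)-5-hydroxy-3,3-dimethyl-7-oxooctanal (rests as its six-membered lactol) | CC(=O)C[C@@H](O)CC(C)(C)CC=O | intermediate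
6 | (4S)-2,4-dihydroxy-2,6,6-trimethylcyclohexane-1-carbaldehyde (C1/C2 epimers) | O=CC1C(C)(O)C[C@@H](O)CC1(C)C | intermediate
7 | (R)-4-hydroxy-2,6,6-trimethylcyclohex-1-ene-1-carbaldehyde | O=CC1=C(C)C[C@@H](O)CC1(C)C | intermediate
8 | (R)-4-ethynyl-3,5,5-trimethylcyclohex-3-en-1-ol | C#CC1=C(C)C[C@@H](O)CC1(C)C | intermediate
9 | ethyl acetoacetate | CCOC(=O)CC(C)=O | starting material
10 | ethyl (E)-3-(trifluoromethanesulfonyloxy)but-2-enoate | CCOC(=O)/C=C(\C)OS(=O)(=O)C(F)(F)F | intermediate
11 | ethyl (2E)-5-[(4R)-4-hydroxy-2,6,6-trimethylcyclohex-1-en-1-yl]-3-methylpent-2-en-4-ynoate | CCOC(=O)/C=C(\C)C#CC1=C(C)C[C@@H](O)CC1(C)C | intermediate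
12 | (2E)-5-[(4R)-4-hydroxy-2,6,6-trimethylcyclohex-1-en-1-yl]-3-methylpent-2-en-4-yn-1-ol | OC/C=C(\C)C#CC1=C(C)C[C@@H](O)CC1(C)C | intermediate
13 | [(2E)-5-[(4R)-4-hydroxy-2,6,6-trimethylcyclohex-1-en-1-yl]-3-methylpent-2-en-4-yn-1-yl]triphenylphosphonium bromide | [Br-].c1ccccc1[P+](c1ccccc1)(c1ccccc1)C/C=C(\C)C#CC1=C(C)C[C@@H](O)CC1(C)C | intermediate
14 | (R)-α-ionone | CC1=CCCC(C)(C)[C@H]1/C=C/C(C)=O | starting material
15 | (1E)-3-methyl-1-[(1R)-2,6,6-trimethylcyclohex-2-en-1-yl]penta-1,4-dien-3-ol (both C3 epimers) | CC1=CCCC(C)(C)[C@H]1/C=C/C(C)(O)C=C | intermediate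
16 | [(2E,4E)-3-methyl-5-[(1R)-2,6,6-trimethylcyclohex-2-en-1-yl]penta-2,4-dien-1-yl]triphenylphosphonium bromide | [Br-].CC1=CCCC(C)(C)[C@H]1/C=C/C(C)=C/C[P+](c1ccccc1)(c1ccccc1)c1ccccc1 | intermediate
17 | (2E,4E,6E)-2,7-dimethylocta-2,4,6-trienedial | O=C/C(C)=C/C=C/C=C(C)/C=O | starting material
18 | ylide of 16 | CC1=CCCC(C)(C)[C@H]1/C=C/C(C)=C/[CH-][P+](c1ccccc1)(c1ccccc1)c1ccccc1 | intermediate
19 | 20 as the mixture of E and Z isomers at the new C8=C9 bond (carotenoid C11'=C12') | CC1=CCCC(C)(C)[C@H]1/C=C/C(C)=C/C=CC(/C)=C/C=C/C=C(C)/C=O | intermediate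
20 | (2E,4E,6E,8E,10E,12E)-2,7,11-trimethyl-13-[(1R)-2,6,6-trimethylcyclohex-2-en-1-yl]trideca-2,4,6,8,10,12-hexaenal | CC1=CCCC(C)(C)[C@H]1/C=C/C(C)=C/C=C/C(C)=C/C=C/C=C(C)/C=O | intermediate
21 | ylide of 13 | c1ccccc1[P+](c1ccccc1)(c1ccccc1)[CH-]/C=C(\C)C#CC1=C(C)C[C@@H](O)CC1(C)C | intermediate
22 | 23 as the mixture of E and Z isomers at C11=C12 | CC1=CCCC(C)(C)[C@H]1/C=C/C(C)=C/C=C/C(C)=C/C=C/C=C(\C)C=C/C=C(\C)C#CC1=C(C)C[C@@H](O)CC1(C)C | intermediate
23 | (3R,6'R)-7,8-didehydro-β,ε-caroten-3-ol | CC1=CCCC(C)(C)[C@H]1/C=C/C(C)=C/C=C/C(C)=C/C=C/C=C(C)/C=C/C=C(\C)C#CC1=C(C)C[C@@H](O)CC1(C)C | target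

**Step count**
Total steps: 12. Longest linear sequence: 8 (steps 1, 2, 3, 4, 6, 7, 8, 12).

**Steps most likely to fail**

Step 3. Possible failures are double addition of acetone to both formyl groups, self-aldol oligomerisation of the dialdehyde, loss of the C3 hydroxyl by elimination, and erosion of enantioselectivity through retro-aldol equilibration. The fallback builds the same keto aldehyde stepwise with reagent control; it sets out from 1 and comes back at 7. NaBH4 reduction of 1 in THF gives 4,4-dimethyltetrahydro-2H-pyran-2-one F1, which already differentiates the two termini. i-Bu2AlH at −78 °C gives 4,4-dimethyltetrahydro-2H-pyran-2-ol F2. Asymmetric methallylboration of this lactol with the B-methallyldiisopinocampheylborane enantiomer that delivers to the Re face of the aldehyde (expected: the reagent from (−)-α-pinene), followed by oxidative work-up, gives (R)-3,3,7-trimethyloct-7-ene-1,5-diol F3. TEMPO/PhI(OAc)2 oxidises only the primary alcohol, and the resulting lactol is carried on to (R)-4,4-dimethyl-6-(2-methylallyl)tetrahydro-2H-pyran-2-one F4. i-Bu2AlH at −78 °C gives (6R)-4,4-dimethyl-6-(2-methylallyl)tetrahydro-2H-pyran-2-ol F5. Ozonolysis (O3, then Me2S) unveils the methyl ketone and gives 5 as its lactol, which piperidinium acetate cyclises and dehydrates to 7.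

Step 4. Possible failures are slow addition of the phosphonate anion to the hindered conjugated aldehyde, base-induced vinylogous elimination of the hydroxyl, and conjugate addition of methanol. The fallback replaces the diazo homologation by a dibromo-olefination and rearrangement; it sets out from 7 and comes back at 8. TBSCl/imidazole gives (R)-4-(tert-butyldimethylsilyloxy)-2,6,6-trimethylcyclohex-1-ene-1-carbaldehyde F6. CBr4/PPh3 (Corey–Fuchs olefination) gives (R)-tert-butyl{[4-(2,2-dibromovinyl)-3,5,5-trimethylcyclohex-3-en-1-yl]oxy}dimethylsilane F7. n-BuLi (2.2 equiv, THF, −78 °C) gives (R)-tert-butyl[(4-ethynyl-3,5,5-trimethylcyclohex-3-en-1-yl)oxy]dimethylsilane F8, and Bu4NF removes the silyl group to give 8.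

Step 12. Possible failures are scrambling of the C9=C10 geometry through the delocalised ylide, incomplete thermal relaxation at C11=C12, and growth of the 9Z isomer on heating. The fallback uses a phosphonate carbanion, which should form the new alkene E-selectively without a thermal isomerisation; it sets out from 12 (and uses 20) and comes back at 23. NBS/Me2S at −20 °C, selective for the allylic alcohol, gives (R)-4-[(3E)-5-bromo-3-methylpent-3-en-1-yn-1-yl]-3,5,5-trimethylcyclohex-3-en-1-ol F9. Michaelis–Arbuzov reaction with P(OEt)3 at 90 °C gives diethyl [(2E)-5-[(4R)-4-hydroxy-2,6,6-trimethylcyclohex-1-en-1-yl]-3-methylpent-2-en-4-yn-1-yl]phosphonate F10. Horner–Wadsworth–Emmons olefination of 20 with the anion of F10 (NaN(SiMe3)2, 2.1 equiv, THF, −78 °C → 0 °C) gives 23.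

**Further compounds**
F1 | step 3 | 4,4-dimethyltetrahydro-2H-pyran-2-one | O=C1CC(C)(C)CCO1
F2 | step 3 | 4,4-dimethyltetrahydro-2H-pyran-2-ol | OC1CC(C)(C)CCO1
F3 | step 3 | (R)-3,3,7-trimethyloct-7-ene-1,5-diol | C=C(C)C[C@@H](O)CC(C)(C)CCO
F4 | step 3 | (R)-4,4-dimethyl-6-(2-methylallyl)tetrahydro-2H-pyran-2-one | C=C(C)C[C@@H]1CC(C)(C)CC(=O)O1
F5 | step 3 | (6R)-4,4-dimethyl-6-(2-methylallyl)tetrahydro-2H-pyran-2-ol (both anomers) | C=C(C)C[C@@H]1CC(C)(C)CC(O)O1
F6 | step 4 | (R)-4-(tert-butyldimethylsilyloxy)-2,6,6-trimethylcyclohex-1-ene-1-carbaldehyde | O=CC1=C(C)C[C@@H](O[Si](C)(C)C(C)(C)C)CC1(C)C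
F7 | step 4 | (R)-tert-butyl{[4-(2,2-dibromovinyl)-3,5,5-trimethylcyclohex-3-en-1-yl]oxy}dimethylsilane | BrC(Br)=CC1=C(C)C[C@@H](O[Si](C)(C)C(C)(C)C)CC1(C)C
F8 | step 4 | (R)-tert-butyl[(4-ethynyl-3,5,5-trimethylcyclohex-3-en-1-yl)oxy]dimethylsilane | C#CC1=C(C)C[C@@H](O[Si](C)(C)C(C)(C)C)CC1(C)C
F9 | step 12 | (R)-4-[(3E)-5-bromo-3-methylpent-3-en-1-yn-1-yl]-3,5,5-trimethylcyclohex-3-en-1-ol | BrC/C=C(\C)C#CC1=C(C)C[C@@H](O)CC1(C)C
F10 | step 12 | diethyl [(2E)-5-[(4R)-4-hydroxy-2,6,6-trimethylcyclohex-1-en-1-yl]-3-methylpent-2-en-4-yn-1-yl]phosphonate | CCOP(=O)(OCC)C/C=C(\C)C#CC1=C(C)C[C@@H](O)CC1(C)C
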